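**Retrosynthetic overview**

1. The route rests on the trans-decalin: ring A (C1–C5 and C10, gem-dimethyl on C4) and ring B (C5–C10) with the angular methyl on C10 and the tetrasubstituted C8=C9 alkene (methyl on C8, the C11–C12 chain on C9; drimane locants). This is read as the imprint of a head-to-tail cation–olefin cyclisation that ends at C9.
2. The ylidene-butenolide is cut at its exocyclic C=C: vinylogous Mukaiyama aldol of a 2-silyloxyfuran with an (E)-enal, then elimination; the lactone ring is brought in intact.
3. The enal is cut at the C12–C(sp2) bond: B-alkyl Suzuki coupling of the bicyclic chloride (through its Grignard reagent) with a (Z)-iodoallylic alcohol made by anti-hydroalumination/iodination of monosilylated butynediol. A copper-catalysed carbomagnesiation of that alkynol is avoided because the β-silyloxy alkenylmagnesium would collapse to an allenol.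
4. The chloride is cut at C4–C5 and C9–C10: ring A, then ring B, close in one cationic cascade from an acyclic (3Z,7E)-silyl triene, with silicon on C9 fixing the alkene at C8=C9.
5. The triene comes from geranyl bromide, 1-(trimethylsilyl)propyne, MeMgBr and ethylene oxide.

Key step: step 4

Remark on the chemistry (assumption): the (R) antipode of 2-benzyloxy-2'-hydroxy-1,1'-binaphthyl is taken to be the one that delivers the 5S,10S series, by analogy with related polyprenoid cyclisations; if the sense of induction is opposite on this substrate, the (S) ligand is used under the same conditions.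

Abbreviations: TBS = tert-butyldimethylsilyl; Dec = (4aS,8aS)-2,5,5,8a-tetramethyl-3,4,4a,5,6,7,8,8a-octahydronaphthalen-1-yl.

**Route**

Step 1
Reactants: 1 1-(trimethylsilyl)propyne; 2 geranyl bromide
Product: 4 trimethyl[(5E)-6,10-dimethylundeca-5,9-dien-1-yn-1-yl]silane, via 3-lithio-1-(trimethylsilyl)propyne 3 (not isolated)
Conditions: n-BuLi, THF, −78 to −20 °C; then 2, −78 °C to rt
Reagents that add atoms: none
Why: Propargylic lithiation of the silylpropyne and SN2 alkylation by the primary allylic bromide, the silyl group steering the ambident anion to react at its CH2 terminus (alkyne, not allene) while the (E) alkene of the geranyl unit is untouched.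

Step 2
Reactants: 4 trimethyl[(5E)-6,10-dimethylundeca-5,9-dien-1-yn-1-yl]silane; 5 ethylene oxide
Product: 7 (3Z,7E)-4,8,12-trimethyl-3-(trimethylsilyl)trideca-3,7,11-trien-1-ol, via alkenylmagnesium bromide 6 (not isolated)
Conditions: MeMgBr (3 equiv), Ni(acac)2 (10 mol %), Me3Al (10 mol %), THF, rt; then CuI (10 mol %), 5 (excess), −30 to 0 °C; aq NH4Cl
Reagents that add atoms: methylmagnesium bromide, C[Mg]Br
Why: Nickel-catalysed syn-carbomagnesiation of a 1-silylalkyne puts methyl on the carbon remote from silicon and magnesium on the silicon-bearing carbon, and copper-catalysed epoxide opening by the alkenyl Grignard reagent proceeds with retention, so that silicon ends up cis to the long chain and the hydroxyethyl group cis to the new methyl (3Z).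

Step 3
Reactants: 7 (3Z,7E)-4,8,12-trimethyl-3-(trimethylsilyl)trideca-3,7,11-trien-1-ol
Product: 8 [(3Z,7E)-1-chloro-4,8,12-trimethyltrideca-3,7,11-trien-3-yl]trimethylsilane
Conditions: PPh3, CCl4, CH2Cl2, 0 °C to rt
Reagents that add atoms: carbon tetrachloride, ClC(Cl)(Cl)Cl
Why: Appel reaction, an SN2 displacement of the alkoxyphosphonium by chloride at the primary carbon under neutral conditions that leave the vinylsilane and the trisubstituted alkenes untouched.

Step 4
Reactants: 8 [(3Z,7E)-1-chloro-4,8,12-trimethyltrideca-3,7,11-trien-3-yl]trimethylsilane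
Product: 9 (4aS,8aS)-1-(2-chloroethyl)-2,5,5,8a-tetramethyl-3,4,4a,5,6,7,8,8a-octahydronaphthalene
Conditions: (R)-2-benzyloxy-2'-hydroxy-1,1'-binaphthyl (1.1 equiv), SnCl4 (1.0 equiv), toluene, −78 °C
Reagents that add atoms: none
Why: Proposed new method: the SnCl4-bound binaphthol monoether is a strong but bulky chiral Brønsted acid that should protonate the unhindered terminal isopropylidene alkene at C3 from one enantioface, the tertiary C4 cation is then captured by the (E)-C5=C10 alkene and the resulting C10 cation by the silicon-bearing carbon C9 of the C8=C9 vinylsilane, which places the charge on C8, β to silicon, and loss of the Me3Si group returns the alkene to C8=C9 only. The closest known reaction types are the enantioselective proton-initiated cyclisations of polyprenoids with these Lewis acid-assisted Brønsted acids (arene-, hydroxyl- and carboxyl-terminated) and the vinylsilane-terminated cation–olefin cyclisation, which have not been combined on a fully substituted vinylsilane. Ring A closes 6-endo-trig (C4–C5 bond) and ring B closes 6-endo-trig (C9–C10 bond). C5 and C10 are set relative to each other by anti addition across the (E) central alkene in a chair–chair fold, which gives the trans ring fusion, and their absolute configuration (5S,10S) by the enantioface of C3 that the chiral acid protonates. The step needs protonation of the terminal alkene in preference to protodesilylation of the vinylsilane, which the steric shielding of the tetrasubstituted silyl alkene toward the bulky acid should secure, and it needs regiocontrol of the final alkene, which silicon on C9 cis to C7 secures because the C9–Si bond becomes axial and parallel to the empty orbital on C8; the primary chloride is inert to the acid.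

Step 5
Reactants: 10 but-2-yne-1,4-diol
Product: 11 4-[(tert-butyldimethylsilyl)oxy]but-2-yn-1-ol
Conditions: NaH (1.0 equiv), THF, 0 °C to rt; then TBSCl (1.0 equiv)
Reagents that add atoms: tert-butyldimethylsilyl chloride, CC(C)(C)[Si](C)(C)Cl
Why: Monosilylation of a symmetrical diol through its sparingly soluble monosodium alkoxide, which reacts once with TBSCl (O-silylation).

Step 6
Reactants: 11 4-[(tert-butyldimethylsilyl)oxy]but-2-yn-1-ol
Product: 13 (2Z)-4-[(tert-butyldimethylsilyl)oxy]-3-iodobut-2-en-1-ol, via cyclic alkenylaluminate 12 (not isolated)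
Conditions: NaAlH2(OCH2CH2OMe)2 (1.1 equiv), THF, 0 °C; then I2, −78 to 0 °C
Reagents that add atoms: iodine, II
Why: Hydroxyl-directed anti-hydroalumination (hydride to C2 and aluminium to C3 inside a five-membered alkoxyaluminate) followed by iodinolysis with retention gives the (2Z) iodide with iodine cis to CH2OH, and keeping the mixture at or below 0 °C holds back β-elimination of the silyloxy group to an allenol.

Step 7
Reactants: 9 (4aS,8aS)-1-(2-chloroethyl)-2,5,5,8a-tetramethyl-3,4,4a,5,6,7,8,8a-octahydronaphthalene; 13 (2Z)-4-[(tert-butyldimethylsilyl)oxy]-3-iodobut-2-en-1-ol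
Product: 16 (2E)-3-{[(tert-butyldimethylsilyl)oxy]methyl}-5-Dec-pent-2-en-1-ol, via Grignard reagent 14 (not isolated), via B-alkyl-9-BBN 15 (not isolated)
Conditions: Mg, THF, reflux; B-methoxy-9-BBN, −78 °C to rt; then 13, PdCl2(dppf) (5 mol %), AsPh3, aq K3PO4, DMF, rt
Reagents that add atoms: none
Why: Magnesium insertion into the primary chloride, alkyl transfer to boron and B-alkyl Suzuki–Miyaura coupling join C12 to the alkenyl carbon with retention of the alkene geometry (the chain takes the place of iodine, cis to CH2OH, giving the (2E) alcohol), the free hydroxyl and the silyl ether being tolerated and the dppf ligand holding back β-hydride elimination.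

Step 8
Reactants: 16 (2E)-3-{[(tert-butyldimethylsilyl)oxy]methyl}-5-Dec-pent-2-en-1-ol
Product: 17 (2E)-3-{[(tert-butyldimethylsilyl)oxy]methyl}-5-Dec-pent-2-enal
Conditions: MnO2, CH2Cl2, rt
Reagents that add atoms: none
Why: Chemoselective oxidation of the allylic alcohol by MnO2 under neutral conditions, which leaves the alkene geometry, the silyl ether and the isolated tetrasubstituted alkene untouched.

Step 9
Reactants: 18 4-methylfuran-2(5H)-one
Product: 19 tert-butyldimethyl[(4-methylfuran-2-yl)oxy]silane
Conditions: TBSOTf, Et3N, CH2Cl2, 0 °C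
Reagents that add atoms: tert-butyldimethylsilyl trifluoromethanesulfonate, CC(C)(C)[Si](C)(C)OS(=O)(=O)C(F)(F)F
Why: Soft enolisation of the butenolide at its γ-CH2 and O-silylation give the aromatic 2-silyloxyfuran (silyl dienol ether formation).

Step 10
Reactants: 17 (2E)-3-{[(tert-butyldimethylsilyl)oxy]methyl}-5-Dec-pent-2-enal; 19 tert-butyldimethyl[(4-methylfuran-2-yl)oxy]silane
Product: 21 (5Z)-5-[(2E)-3-{[(tert-butyldimethylsilyl)oxy]methyl}-5-Dec-pent-2-en-1-ylidene]-4-methylfuran-2(5H)-one, via aldol silyl ether 20 (not isolated)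
Conditions: TBSOTf (10 mol %), CH2Cl2, −78 °C; then DBU, −78 °C to rt
Reagents that add atoms: none
Why: Vinylogous Mukaiyama aldol addition of the silyloxyfuran through C5 to the aldehyde carbon (1,2-addition) with silyl transfer, then E1cB elimination of silanolate from the γ-deprotonated butenolide, the (5Z) ylidene geometry being favoured because the (5E) isomer would press the side chain against the C4 methyl, while the (2E) alkene of the enal is carried through unchanged.

Step 11
Reactants: 21 (5Z)-5-[(2E)-3-{[(tert-butyldimethylsilyl)oxy]methyl}-5-Dec-pent-2-en-1-ylidene]-4-methylfuran-2(5H)-one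
Product: 22 (5Z)-5-[(2E)-3-(hydroxymethyl)-5-Dec-pent-2-en-1-ylidene]-4-methylfuran-2(5H)-one (CNP0288110.2)
Conditions: HF·pyridine, pyridine, THF, 0 °C
Reagents that add atoms: none
Why: Fluoride cleavage of the primary allylic silyl ether under buffered, non-basic conditions that spare the base-sensitive ylidene-butenolide and the triene (desilylation).

**Compound list**

1 | 1-(trimethylsilyl)propyne | CC#C[Si](C)(C)C | starting material
2 | geranyl bromide, (2E)-1-bromo-3,7-dimethylocta-2,6-diene | CC(C)=CCC/C(C)=C/CBr | starting material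
3 | 3-lithio-1-(trimethylsilyl)propyne | [Li]CC#C[Si](C)(C)C | intermediate
4 | trimethyl[(5E)-6,10-dimethylundeca-5,9-dien-1-yn-1-yl]silane | CC(C)=CCC/C(C)=C/CCC#C[Si](C)(C)C | intermediate
5 | ethylene oxide | C1CO1 | starting material
6 | [(1Z,5E)-2,6,10-trimethyl-1-(trimethylsilyl)undeca-1,5,9-trien-1-yl]magnesium bromide (Mg cis to the C2 methyl) | CC(C)=CCC/C(C)=C/CC/C(C)=C(/[Mg]Br)[Si](C)(C)C | intermediate
7 | (3Z,7E)-4,8,12-trimethyl-3-(trimethylsilyl)trideca-3,7,11-trien-1-ol | CC(C)=CCC/C(C)=C/CC/C(C)=C(/CCO)[Si](C)(C)C | intermediate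
8 | [(3Z,7E)-1-chloro-4,8,12-trimethyltrideca-3,7,11-trien-3-yl]trimethylsilane | CC(C)=CCC/C(C)=C/CC/C(C)=C(/CCCl)[Si](C)(C)C | intermediate
9 | (4aS,8aS)-1-(2-chloroethyl)-2,5,5,8a-tetramethyl-3,4,4a,5,6,7,8,8a-octahydronaphthalene | ClCCC1=C(C)CC[C@H]2C(C)(C)CCC[C@]12C | intermediate
10 | but-2-yne-1,4-diol | OCC#CCO | starting material
11 | 4-[(tert-butyldimethylsilyl)oxy]but-2-yn-1-ol | OCC#CCO[Si](C)(C)C(C)(C)C | intermediate
12 | sodium bis(2-methoxyethoxy)aluminate with a five-membered Al–O–CH2–CH=C ring, CH2OTBS on the aluminium-bound alkene carbon | [Na+].COCCO[Al-]1(OCCOC)OCC=C1CO[Si](C)(C)C(C)(C)C | intermediate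
13 | (2Z)-4-[(tert-butyldimethylsilyl)oxy]-3-iodobut-2-en-1-ol | OC/C=C(\I)CO[Si](C)(C)C(C)(C)C | intermediate
14 | (2-Dec-ethyl)magnesium chloride | Cl[Mg]CCC1=C(C)CC[C@H]2C(C)(C)CCC[C@]12C | intermediate
15 | 9-(2-Dec-ethyl)-9-borabicyclo[3.3.1]nonane | C(CC1=C(C)CC[C@H]2C(C)(C)CCC[C@]12C)B1C2CCCC1CCC2 | intermediate
16 | (2E)-3-{[(tert-butyldimethylsilyl)oxy]methyl}-5-Dec-pent-2-en-1-ol | OC/C=C(/CO[Si](C)(C)C(C)(C)C)CCC1=C(C)CC[C@H]2C(C)(C)CCC[C@]12C | intermediate
17 | (2E)-3-{[(tert-butyldimethylsilyl)oxy]methyl}-5-Dec-pent-2-enal | O=C/C=C(/CO[Si](C)(C)C(C)(C)C)CCC1=C(C)CC[C@H]2C(C)(C)CCC[C@]12C | intermediate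
18 | 4-methylfuran-2(5H)-one | CC1=CC(=O)OC1 | starting material
19 | tert-butyldimethyl[(4-methylfuran-2-yl)oxy]silane | Cc1coc(O[Si](C)(C)C(C)(C)C)c1 | intermediate
20 | 5-{(2E)-1-[(tert-butyldimethylsilyl)oxy]-3-{[(tert-butyldimethylsilyl)oxy]methyl}-5-Dec-pent-2-en-1-yl}-4-methylfuran-2(5H)-one (mixture of diastereomers at the lactone C5 and the carbinol carbon) | CC1=CC(=O)OC1C(O[Si](C)(C)C(C)(C)C)/C=C(/CO[Si](C)(C)C(C)(C)C)CCC1=C(C)CC[C@H]2C(C)(C)CCC[C@]12C | intermediate
21 | (5Z)-5-[(2E)-3-{[(tert-butyldimethylsilyl)oxy]methyl}-5-Dec-pent-2-en-1-ylidene]-4-methylfuran-2(5H)-one | CC1=CC(=O)O/C1=C\C=C(\CO[Si](C)(C)C(C)(C)C)CCC1=C(C)CC[C@H]2C(C)(C)CCC[C@]12C | intermediate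
22 | (5Z)-5-[(2E)-3-(hydroxymethyl)-5-Dec-pent-2-en-1-ylidene]-4-methylfuran-2(5H)-one | CC1=CC(=O)O/C1=C\C=C(\CO)CCC1=C(C)CC[C@H]2C(C)(C)CCC[C@]12C | target

**Step count**

Total: 11 steps. Longest linear sequence: 8 steps (steps 1, 2, 3, 4, 7, 8, 10, 11).

**Steps most likely to fail, with fallbacks**

1. Step 4. The acid may protodesilylate the vinylsilane before ring closure, the cascade may stop after ring A, or enantioface discrimination at C3 may be modest, since bond formation between the quaternary C10 and the fully substituted C9 is crowded. The fallback gives up the silicon-terminated closure for a carboxyl-terminated one, which is known for these SnCl4–binaphthol acids, and makes the C8=C9 alkene afterwards. It sets out from silylalkyne 4 and comes back at chloride 9. K2CO3 in MeOH removes the alkyne silyl group to give (5E)-6,10-dimethylundeca-5,9-dien-1-yne F1. Zirconium-catalysed carboalumination (Me3Al, Cp2ZrCl2), conversion to the alanate with n-BuLi and opening of ethylene oxide 5 should give (3E,7E)-4,8,12-trimethyltrideca-3,7,11-trien-1-ol F2. TEMPO and PhI(OAc)2 in aqueous MeCN oxidise it to (3E,7E)-4,8,12-trimethyltrideca-3,7,11-trienoic acid F3. Proton-initiated cyclisation with the same SnCl4–binaphthol acid should give (+)-sclareolide F4, a crystalline lactone whose enantiomeric purity can be raised by recrystallisation. LiAlH4 reduces it to (1R,2R,4aS,8aS)-1-(2-hydroxyethyl)-2,5,5,8a-tetramethyldecahydronaphthalen-2-ol F5, and Ac2O in pyridine acetylates only the primary hydroxyl to give 2-[(1R,2R,4aS,8aS)-2-hydroxy-2,5,5,8a-tetramethyldecahydronaphthalen-1-yl]ethyl acetate F6. PPh3/I2 dehydrates the tertiary alcohol towards the tetrasubstituted alkene, 2-Dec-ethyl acetate F7; K2CO3 in MeOH frees 2-Dec-ethanol F8; and the Appel conditions of step 3 convert F8 into chloride 9.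

2. Step 2. The α-silyl alkenylmagnesium intermediate may lose its geometry while the slow copper-mediated epoxide opening at a fully substituted alkenyl carbon proceeds, and capture may be incomplete. The fallback makes the C2–C3 bond by palladium coupling instead of by epoxide opening, through an isolable alkenyl iodide. It sets out from silylalkyne 4 and comes back at alcohol 7. The carbomagnesiation mixture is quenched with I2 to give [(1E,5E)-1-iodo-2,6,10-trimethylundeca-1,5,9-trien-1-yl]trimethylsilane F9, which can be freed of its geometric isomer by chromatography. Stille coupling with tributyl(vinyl)stannane (Pd(PPh3)4, CuI, DMF) should give, with retention, trimethyl[(3Z,7E)-4,8,12-trimethyltrideca-1,3,7,11-tetraen-3-yl]silane F10. 9-BBN followed by NaOH/H2O2 hydroborates only the monosubstituted vinyl group at its terminus and gives alcohol 7.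

3. Step 10. The silyloxyfuran may add in the 1,4 sense, the elimination may be incomplete or give a (5E)/(5Z) mixture, and prolonged exposure to DBU may expel silyloxide from the allylic CH2OTBS group of the extended trienyl lactone. The fallback builds the lactone on an alkyne instead of by aldol chemistry. It sets out from enal 17 and comes back at silyl ether 21. Lithiated (trimethylsilyl)diazomethane (Colvin rearrangement) converts the aldehyde into the terminal enyne tert-butyldimethyl({(2E)-2-[2-Dec-ethyl]pent-2-en-4-yn-1-yl}oxy)silane F11. Sonogashira coupling with commercial (Z)-3-iodobut-2-enoic acid (Pd(PPh3)4, CuI, Et3N, MeCN) is followed in the same flask by 5-exo-dig anti addition of the carboxylate to the alkyne, which should give the (5Z)-ylidene butenolide 21 directly.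

**Further compounds**

F1 | step 4 | (5E)-6,10-dimethylundeca-5,9-dien-1-yne | CC(C)=CCC/C(C)=C/CCC#C
F2 | step 4 | (3E,7E)-4,8,12-trimethyltrideca-3,7,11-trien-1-ol | CC(C)=CCC/C(C)=C/CC/C(C)=C/CCO
F3 | step 4 | (3E,7E)-4,8,12-trimethyltrideca-3,7,11-trienoic acid | CC(C)=CCC/C(C)=C/CC/C(C)=C/CC(=O)O
F4 | step 4 | (+)-sclareolide, (3aR,5aS,9aS,9bR)-3a,6,6,9a-tetramethyldecahydronaphtho[2,1-b]furan-2(1H)-one | O=C1C[C@H]2[C@](C)(O1)CC[C@H]1C(C)(C)CCC[C@]21C
F5 | step 4 | (1R,2R,4aS,8aS)-1-(2-hydroxyethyl)-2,5,5,8a-tetramethyldecahydronaphthalen-2-ol | OCC[C@H]1[C@](C)(O)CC[C@H]2C(C)(C)CCC[C@]12C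
F6 | step 4 | 2-[(1R,2R,4aS,8aS)-2-hydroxy-2,5,5,8a-tetramethyldecahydronaphthalen-1-yl]ethyl acetate | CC(=O)OCC[C@H]1[C@](C)(O)CC[C@H]2C(C)(C)CCC[C@]12C
F7 | step 4 | 2-Dec-ethyl acetate | CC(=O)OCCC1=C(C)CC[C@H]2C(C)(C)CCC[C@]12C
F8 | step 4 | 2-Dec-ethanol | OCCC1=C(C)CC[C@H]2C(C)(C)CCC[C@]12C
F9 | step 2 | [(1E,5E)-1-iodo-2,6,10-trimethylundeca-1,5,9-trien-1-yl]trimethylsilane | CC(C)=CCC/C(C)=C/CC/C(C)=C(/I)[Si](C)(C)C
F10 | step 2 | trimethyl[(3Z,7E)-4,8,12-trimethyltrideca-1,3,7,11-tetraen-3-yl]silane | CC(C)=CCC/C(C)=C/CC/C(C)=C(/C=C)[Si](C)(C)C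
F11 | step 10 | tert-butyldimethyl({(2E)-2-[2-Dec-ethyl]pent-2-en-4-yn-1-yl}oxy)silane | C#C/C=C(/CO[Si](C)(C)C(C)(C)C)CCC1=C(C)CC[C@H]2C(C)(C)CCC[C@]12C
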